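## Structural features

The target is a flavone: benzo ring A (C4a to C8a) is fused to pyranone ring C (O1, C2, C3, C4). Ring B (4-methoxyphenyl) sits at C2, a methoxy group at C3, free hydroxyls at C5 and C7, and a 1-(4-hydroxyphenyl)ethyl group at C8 whose aryl ring is ring D. The only stereocentre is the methine Cα between C8 and ring D. It is R (ring A outranks ring D, then methyl, then hydrogen) and has no neighbouring stereocentre, so a reagent or catalyst must set it. Ring A is substituted everywhere except C6: oxygen at C5, C7 and C8a, carbon at C4a and C8. The Cα–C8 bond is fragile: strong acid can protonate the electron-rich ring at C8 and expel the 1-arylethyl cation, which would racemise or remove the side chain. A free 5-hydroxyl under strong acid is a second hazard, because ring C can reopen and reclose on the other oxygen and so move the side chain from C8 to C6. Three phenols must finally be freed beside two methyl ethers. The real difficulty is twofold: placing carbon at C8 with O1 told apart from the C5 and C7 oxygens, and fixing the configuration of a 1,1-diarylethane with two electron-rich aryl groups. The key step uses the fact that C8a (oxygen) and C8 (carbon) are adjacent and that C7, on the other side of C8, bears oxygen. This is the pattern left when an oxygen–carbon pair adds across an aryne with one flanking alkoxy group, and the new oxygen emerges as the only free phenol, the future O1.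

## Logic of the disconnections

20 to 19: the three O–H bonds at C5, C7 and ring D are traced back to O–benzyl bonds. Benzyl ethers leave by neutral hydrogenolysis, which spares the methyl ethers, the pyranone and the acid-sensitive C8–Cα bond and gives no chance for a C8-to-C6 shift. The gain is that every earlier intermediate has at most one free phenol. The forward step must not reduce the C2–C3 double bond or disturb Cα.

19 to 16 and 17 (through 18): ring C is opened at O1–C2 and at C2–C3. This removes ring B and ring C in one operation and brings the C3 methoxy group in as a methyl ether, so no late selective methylation is needed. The forward step must aroylate the enolate carbon of 16 and then close through the phenol. Because the C5 oxygen of 18 is benzylated, closure can only give the 8-substituted isomer.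

16 to 15 to 14: the C4a–C4 bond is cut and the acyl group is returned to the phenol oxygen, then the ester C–O bond is cut. Parking the acyl group on the future O1 uses the one free phenol to steer C-acylation to C4a rather than C6. The gain is a diarylethane phenol with no ring C carbons. The forward rearrangement needs a Lewis acid mild enough for three benzyl ethers and the stereocentre, and ortho rather than para migration.

14 to 13: the Cα–H bond and one methyl C–H bond are removed, giving a 1,1-diarylethene. The phenol beside the alkene can anchor a chiral catalyst, so the stereocentre is set separately from skeletal bond formation. The gain is an achiral precursor. The forward step must select one face of an alkene flanked on ring A by two ortho substituents.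

13 to 8 and 9 (through 12, 11 and 10): the C8a–O and C8–Cα bonds are cut together. One carbonyl group then supplies both the future O1 and Cα with its methyl group and ring D, and the regiochemistry follows from the ether at C7. The gain is the largest of the route: a symmetrical phenol derivative and a simple ketone. The forward step must make the carbonyl oxygen of an enolisable ketone add to the aryne faster than its enolate, and must release 13 before more aryne captures it.

8 to 6 to 2 to 1: the O–S bond and the C–Si bond are cut. A carbamate on the phenol oxygen directs metalation to the position between itself and an ether oxygen, and both such positions of 1 are equivalent. The gain is a purchasable symmetrical phenol. The forward steps must metalate the ring without touching the benzylic ether protons, and must remove the carbamate without cleaving the C–Si bond.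

## Other disconnections considered

Alternative 1: The cut is the C4a–C5 bond, so ring C exists first and ring A is closed onto it last.
- Forward step: the precursor is pyranone keto ester A2, methyl (5S)-5-[4-(benzyloxy)phenyl]-4-[5-methoxy-6-(4-methoxyphenyl)-4-oxo-4H-pyran-2-yl]-3-oxohexanoate. Its chain holds the future C8, C7, C6 and C5 and the preformed stereocentre. The S label describes the same spatial arrangement as R in the product, because ring D outranks the sp3 neighbour. A magnesium alkoxide would generate the dienolate, the carbon that becomes C4a would attack the ester carbonyl (Claisen-type closure), and enolisation would give dihydroxyflavone A1.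
- In its favour: the closure imitates polyketide biosynthesis, a known reaction type. No regiochemical question arises on ring A, because C8 carries its substituent before the ring exists. No electrophilic acylation of an acid-sensitive diarylethane is needed. On these three points it is better than the chosen plan, whose key step is untested and whose step 7 exposes the stereocentre to a Lewis acid.
- Against it: A2 is much harder to make than 8 and 9. The stereocentre must be set early and carried next to the carbon that is deprotonated. The more acidic methylene between ketone and ester can instead attack the C4 carbonyl, and an alkoxide can open the pyranone at C2.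
- Comparison: the end game is equal (one hydrogenolysis from A1 to 20, as from 19 to 20). Building A2 would probably make this the longest of the four routes. Mechanistic risk is spread over several ordinary steps instead of concentrated in one new one.

Alternative 2: Three bonds of ring A are cut (C8a–C8, C7–C6, C4a–C8a).
- Forward step: the four-carbon partner is 3-ethoxycyclobut-2-en-1-one A4 and the two-carbon partner is siloxyalkyne A5, {[(3R)-3-(4-benzyloxyphenyl)but-1-yn-1-yl]oxy}tri(propan-2-yl)silane. Heating would open A4 to a vinylketene, which adds to A5; a second 4π opening, 6π closure and tautomerisation would give phenol A3.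
- In its favour: the benzannulation is a known reaction type and regiospecific by mechanism. It is convergent. Like 13, A3 has a single free phenol, the future O1, with the other two oxygens differentiated. The thermal conditions are neutral. On precedent it is better than the chosen key step, and on the single free phenol it is equal.
- Against it: the stereocentre of A5 is propargylic and benzylic. The usual ynolate routes to siloxyalkynes start from an ester in which this carbon would be the enolisable α-carbon, so its configuration is at risk before the key step. The C5 ethyl ether must later be removed beside two methyl ethers with a chelating Lewis acid, on a molecule whose side chain is acid-labile and whose free 5-hydroxyl then permits the C8-to-C6 shift. The C7 silyl ether must be carried or exchanged.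
- Comparison: ring C must still be built from A3 by an ortho-acylation, the same problem as step 7 (equal). With the synthesis of A5 counted, the step count is similar to or slightly higher than the chosen plan.

Alternative 3: Both bonds from Cα to the rings are cut, and the CH–CH3 unit comes from ethene A9.
- Forward step: a zerovalent palladium source with a chiral ligand would take up diazonium salt A7 (4-(benzyloxy)benzenediazonium tetrafluoroborate), insert A9, and migrate by β-hydride elimination and re-insertion to the benzylic position. Transmetalation with boronic acid A8 ([2,4-bis(benzyloxy)-6-(methoxymethoxy)phenyl]boronic acid) and reductive elimination would give diarylethane A6.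
- In its favour: this is the most convergent plan and uses the simplest two-carbon building block. Removing the acetal from A6 gives 14 directly, and A8 should be about two steps from 1, so 14 would be reached in fewer steps than in the chosen plan. On convergence and step economy it is better.
- Against it: only the racemic three-component 1,1-diarylation is a known reaction type. Asymmetric induction at a π-benzyl palladium intermediate that can epimerise is unproven, so C–C bond formation and stereocontrol are both uncertain in one step. A8 is an electron-rich boronic acid with two ortho oxygens, prone to protodeboronation and slow to transmetalate. A7 is an energetic salt and A9 a flammable gas under pressure, so it is less safe.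
- Comparison: both key steps go beyond known chemistry. The chosen plan confines the new chemistry to a step that makes no stereocentre and sets the configuration by a known directed hydrogenation. This alternative is shorter but stakes two unknowns on one step.

Key step: step 4

Assumption: 1, 9 and 17 are taken as purchasable. Name, SMILES and R descriptor of 20 agree, as do those of 8 and 13, so no structure needs correction. The sense of induction in step 5 cannot be read from the ligand name, so the ligand antipode that gives R in 14 is to be fixed by one trial.

Step 1
Reactants: 1 3,5-bis(benzyloxy)phenol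
Product: 2 3,5-bis(benzyloxy)phenyl N-isopropylcarbamate
Conditions: i-PrNCO, Et3N (cat.), CH2Cl2, rt
Reagents that add atoms: isopropyl isocyanate, CC(C)N=C=O
Why: Base-catalysed addition of the phenol O–H to the isocyanate (carbamoylation); the N–H carbamate is chosen because it can later be removed under mild E1cB conditions that an N,N-dialkyl carbamate would not allow.

Step 2
Reactants: 2 3,5-bis(benzyloxy)phenyl N-isopropylcarbamate
Product: 6 3,5-bis(benzyloxy)-2-(trimethylsilyl)phenyl N-isopropylcarbamate, via N-silyl carbamate 3 (not isolated), via aryllithium 4 (not isolated), via bis-silyl carbamate 5 (not isolated)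
Conditions: TBSOTf, TMEDA, Et2O, 0 °C to rt; n-BuLi, TMEDA, −78 °C; TMSCl, −78 °C to rt; aq. NaHSO4
Reagents that add atoms: chlorotrimethylsilane, C[Si](C)(C)Cl; tert-butyldimethylsilyl triflate, CC(C)(C)[Si](C)(C)OS(=O)(=O)C(F)(F)F (its silyl group stays in 3 to 5 only); n-butyllithium, [Li]CCCC (its lithium stays in 4 only)
Why: Directed ortho-metalation: with N–H masked in the flask as N-silyl, the carbamate carbonyl holds the base at C2, which is flanked by carbamate and ether oxygen, rather than at C4 between two ethers; at −78 °C the benzylic ether protons and the anionic Fries shift should stay out of play, and acidic work-up removes the N-silyl group.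

Step 3
Reactants: 6 3,5-bis(benzyloxy)-2-(trimethylsilyl)phenyl N-isopropylcarbamate
Product: 8 3,5-bis(benzyloxy)-2-(trimethylsilyl)phenyl trifluoromethanesulfonate, via silylphenol 7 (not isolated)
Conditions: Et2NH, DBU, MeCN, 40 °C; then PhNTf2, rt
Reagents that add atoms: N-phenylbis(trifluoromethanesulfonimide), O=S(=O)(N(c1ccccc1)S(=O)(=O)C(F)(F)F)C(F)(F)F
Why: E1cB cleavage of the N–H carbamate (the amidine base removes N–H, the phenoxide leaves, the isocyanate is trapped by the secondary amine as a urea), then O-sulfonylation of the phenoxide in the same flask; no fluoride or hard nucleophile is present, so the C–Si bond should survive.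

Step 4
Reactants: 8 3,5-bis(benzyloxy)-2-(trimethylsilyl)phenyl trifluoromethanesulfonate; 9 4'-(benzyloxy)acetophenone
Product: 13 3,5-bis(benzyloxy)-2-{1-[4-(benzyloxy)phenyl]ethenyl}phenol, via aryne 10 (not isolated), via benzoxete 11 (not isolated), via o-quinone methide 12 (not isolated)
Conditions: CsF (3 equiv), 9 (4 equiv), MeCN/toluene, 40 °C, 8 added slowly
Reagents that add atoms: none
Why: Proposed new method: fluoride removes the silyl group of 8 and triflate departs to give aryne 10, in which the benzyloxy group beside the triple bond distorts the ring so that the remote carbon is the electrophilic one and negative charge is best placed on the carbon next to the ether. The carbonyl oxygen of 9 therefore bonds to the future C8a and the aryl anion at the future C8 collapses onto the oxocarbenium carbon, a stepwise formal [2+2] addition (4-endo closure of the zwitterion) that gives benzoxete 11. Thermal 4π opening of 11 gives o-quinone methide 12, and transfer of a methyl proton to oxygen, as a 1,5-hydrogen shift or relayed by fluoride so that either alkene geometry is served, restores the aromatic ring as 13; the four-membered ring forms and opens in the same flask, so no ring and no stereocentre remains. The closest known reaction type is the insertion of arynes into the C=O bond of aldehydes and formamides, which gives o-quinone methides through the same benzoxete; an enolisable aryl methyl ketone as carbonyl partner, with tautomerisation as the final event, is the untested part. Regioselectivity is needed and should follow from the alkoxy-induced distortion and inductive effect, the normal behaviour of 3-alkoxyarynes towards heteroatom nucleophiles. Chemoselectivity is needed against C-arylation of the enolate of 9 and against capture of 12 or 13 by a second aryne; an excess of 9, slow addition of 8 and sparingly soluble CsF in a medium of low polarity are meant to keep aryne and free base at low concentration.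

Step 5
Reactants: 13 3,5-bis(benzyloxy)-2-{1-[4-(benzyloxy)phenyl]ethenyl}phenol
Product: 14 3,5-bis(benzyloxy)-2-[(1R)-1-(4-benzyloxyphenyl)ethyl]phenol
Conditions: [Rh(cod)2]BF4 (cat.), (1R,1′R,2S,2′S)-DuanPhos (cat.), H2 (10 bar), Et3N (cat.), MeOH/CH2Cl2, rt
Reagents that add atoms: none
Why: Hydroxyl-directed asymmetric hydrogenation of a 2-(1-arylvinyl)phenol: the phenol oxygen binds the cationic monovalent rhodium centre beside the alkene, so the two aryl groups are told apart by chelation and not by size, and the chiral bisphosphine fixes the face on which hydrogen reaches Cα (R with the ligand antipode chosen as in the assumption); cationic rhodium should not hydrogenolyse benzyl ethers.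

Step 6
Reactants: 14 3,5-bis(benzyloxy)-2-[(1R)-1-(4-benzyloxyphenyl)ethyl]phenol
Product: 15 3,5-bis(benzyloxy)-2-[(1R)-1-(4-benzyloxyphenyl)ethyl]phenyl methoxyacetate
Conditions: MeOCH2COCl, Et3N, DMAP (cat.), CH2Cl2, 0 °C
Reagents that add atoms: methoxyacetyl chloride, COCC(=O)Cl
Why: Nucleophile-catalysed O-acylation of the single free phenol; the basic medium takes up HCl, so the acid-sensitive C8–Cα bond is not exposed.

Step 7
Reactants: 15 3,5-bis(benzyloxy)-2-[(1R)-1-(4-benzyloxyphenyl)ethyl]phenyl methoxyacetate
Product: 16 1-{4,6-bis(benzyloxy)-3-[(1R)-1-(4-benzyloxyphenyl)ethyl]-2-hydroxyphenyl}-2-methoxyethan-1-one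
Conditions: ZrCl4, CH2Cl2, 0 °C to rt
Reagents that add atoms: none
Why: Ortho-Fries rearrangement: the Lewis acid ionises the ester and the acyl group returns to the only open ortho carbon (future C4a), where the product is held as a six-membered metal chelate; ZrCl4 is chosen as a mild promoter that should not cleave aryl benzyl ethers, and the aprotic medium limits protonation at C8.

Step 8
Reactants: 16 1-{4,6-bis(benzyloxy)-3-[(1R)-1-(4-benzyloxyphenyl)ethyl]-2-hydroxyphenyl}-2-methoxyethan-1-one; 17 4-methoxybenzoyl chloride
Product: 19 5,7-bis(benzyloxy)-8-[(1R)-1-(4-benzyloxyphenyl)ethyl]-3-methoxy-2-(4-methoxyphenyl)-4H-chromen-4-one, via 1,3-diketone 18 (not isolated)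
Conditions: LiN(SiMe3)2 (3.2 equiv), THF, −78 °C; 17, −78 °C to rt; AcOH quench, evaporate; AcOH, NaOAc, 100 °C
Reagents that add atoms: none
Why: Direct C-aroylation of the lithium enolate of an o-hydroxyaryl ketone, the one-flask form of the Baker–Venkataraman synthesis (any O-aroyl ester formed is carried to the same diketone by the excess base), followed by cyclodehydration in buffered acetic acid; only the phenol next to C8 is free, so O1–C2 can form in one way only, and the amide base is far too weak to remove the diarylmethine proton.

Step 9
Reactants: 19 5,7-bis(benzyloxy)-8-[(1R)-1-(4-benzyloxyphenyl)ethyl]-3-methoxy-2-(4-methoxyphenyl)-4H-chromen-4-one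
Product: 20 5,7-dihydroxy-8-[(1R)-1-(4-hydroxyphenyl)ethyl]-3-methoxy-2-(4-methoxyphenyl)-4H-chromen-4-one
Conditions: H2 (1 atm), 10% Pd/C, EtOAc/MeOH, rt
Reagents that add atoms: none
Why: Hydrogenolysis of three aryl benzyl ethers over palladium on carbon; the methyl ethers, the pyranone and the C8–Cα bond (no heteroatom on Cα) are inert under these neutral conditions, so Cα stays R and the free 5-hydroxyl never meets strong acid.

Compound list

1 | 3,5-bis(benzyloxy)phenol | Oc1cc(OCc2ccccc2)cc(OCc2ccccc2)c1 | starting material
2 | 3,5-bis(benzyloxy)phenyl N-isopropylcarbamate | CC(C)NC(=O)Oc1cc(OCc2ccccc2)cc(OCc2ccccc2)c1 | intermediate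
3 | 3,5-bis(benzyloxy)phenyl N-(tert-butyldimethylsilyl)-N-isopropylcarbamate | CC(C)N(C(=O)Oc1cc(OCc2ccccc2)cc(OCc2ccccc2)c1)[Si](C)(C)C(C)(C)C | intermediate (not isolated)
4 | [2,4-bis(benzyloxy)-6-{[(tert-butyldimethylsilyl)(isopropyl)carbamoyl]oxy}phenyl]lithium | CC(C)N(C(=O)Oc1cc(OCc2ccccc2)cc(OCc2ccccc2)c1[Li])[Si](C)(C)C(C)(C)C | intermediate (not isolated)
5 | 3,5-bis(benzyloxy)-2-(trimethylsilyl)phenyl N-(tert-butyldimethylsilyl)-N-isopropylcarbamate | CC(C)N(C(=O)Oc1cc(OCc2ccccc2)cc(OCc2ccccc2)c1[Si](C)(C)C)[Si](C)(C)C(C)(C)C | intermediate (not isolated)
6 | 3,5-bis(benzyloxy)-2-(trimethylsilyl)phenyl N-isopropylcarbamate | CC(C)NC(=O)Oc1cc(OCc2ccccc2)cc(OCc2ccccc2)c1[Si](C)(C)C | intermediate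
7 | 3,5-bis(benzyloxy)-2-(trimethylsilyl)phenol | C[Si](C)(C)c1c(O)cc(OCc2ccccc2)cc1OCc1ccccc1 | intermediate (not isolated)
8 | 3,5-bis(benzyloxy)-2-(trimethylsilyl)phenyl trifluoromethanesulfonate | C[Si](C)(C)c1c(OCc2ccccc2)cc(OCc2ccccc2)cc1OS(=O)(=O)C(F)(F)F | intermediate
9 | 4'-(benzyloxy)acetophenone | CC(=O)c1ccc(OCc2ccccc2)cc1 | starting material
10 | 3,5-bis(benzyloxy)benzyne | C1#CC(OCc2ccccc2)=CC(OCc2ccccc2)=C1 | intermediate (not isolated)
11 | 3,5-bis(benzyloxy)-2-[4-(benzyloxy)phenyl]-2-methyl-2H-benzo[b]oxete | CC1(c2ccc(OCc3ccccc3)cc2)Oc2cc(OCc3ccccc3)cc(OCc3ccccc3)c21 | intermediate (not isolated)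
12 | 3,5-bis(benzyloxy)-6-{1-[4-(benzyloxy)phenyl]ethylidene}cyclohexa-2,4-dien-1-one | CC(c1ccc(OCc2ccccc2)cc1)=C1C(=O)C=C(OCc2ccccc2)C=C1OCc1ccccc1 | intermediate (not isolated)
13 | 3,5-bis(benzyloxy)-2-{1-[4-(benzyloxy)phenyl]ethenyl}phenol | C=C(c1ccc(OCc2ccccc2)cc1)c1c(O)cc(OCc2ccccc2)cc1OCc1ccccc1 | intermediate
14 | 3,5-bis(benzyloxy)-2-[(1R)-1-(4-benzyloxyphenyl)ethyl]phenol | Oc1cc(OCc2ccccc2)cc(OCc2ccccc2)c1[C@H](C)c1ccc(OCc2ccccc2)cc1 | intermediate
15 | 3,5-bis(benzyloxy)-2-[(1R)-1-(4-benzyloxyphenyl)ethyl]phenyl methoxyacetate | COCC(=O)Oc1cc(OCc2ccccc2)cc(OCc2ccccc2)c1[C@H](C)c1ccc(OCc2ccccc2)cc1 | intermediate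
16 | 1-{4,6-bis(benzyloxy)-3-[(1R)-1-(4-benzyloxyphenyl)ethyl]-2-hydroxyphenyl}-2-methoxyethan-1-one | COCC(=O)c1c(OCc2ccccc2)cc(OCc2ccccc2)c([C@H](C)c2ccc(OCc3ccccc3)cc2)c1O | intermediate
17 | 4-methoxybenzoyl chloride | COc1ccc(C(=O)Cl)cc1 | starting material
18 | 1-{4,6-bis(benzyloxy)-3-[(1R)-1-(4-benzyloxyphenyl)ethyl]-2-hydroxyphenyl}-2-methoxy-3-(4-methoxyphenyl)propane-1,3-dione (epimers at C2 of the chain) | COc1ccc(C(=O)C(OC)C(=O)c2c(OCc3ccccc3)cc(OCc3ccccc3)c([C@H](C)c3ccc(OCc4ccccc4)cc3)c2O)cc1 | intermediate (not isolated)
19 | 5,7-bis(benzyloxy)-8-[(1R)-1-(4-benzyloxyphenyl)ethyl]-3-methoxy-2-(4-methoxyphenyl)-4H-chromen-4-one | COc1ccc(-c2oc3c([C@H](C)c4ccc(OCc5ccccc5)cc4)c(OCc4ccccc4)cc(OCc4ccccc4)c3c(=O)c2OC)cc1 | intermediate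
20 | 5,7-dihydroxy-8-[(1R)-1-(4-hydroxyphenyl)ethyl]-3-methoxy-2-(4-methoxyphenyl)-4H-chromen-4-one | COc1ccc(-c2oc3c([C@H](C)c4ccc(O)cc4)c(O)cc(O)c3c(=O)c2OC)cc1 | target

Total step count: 9. Longest linear sequence: 9 steps (1 to 20); 9 and 17 enter as purchased materials.

Least certain steps

Step 4 (key step, new method). Three things are most likely to go wrong:
- fluoride-induced enolisation of 9, followed by C-arylation or self-condensation;
- capture of the product phenol or of the o-quinone methide by a second aryne (O-arylation or [4+2] addition);
- failure of the hindered zwitterion to close, so that the aryl anion is simply protonated.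

The fallback uses only known chemistry; it sets out from 2 and returns at 13. Compound 2 is N-silylated and ortho-lithiated as in step 2 to give 4, which is added at −78 °C to ketone 9 to give the lithium alkoxide of the N-silyl carbinol carbamate F1. An organocerium variant is the usual remedy if enolisation of 9 competes. Acidic work-up gives 3,5-bis(benzyloxy)-2-{1-[4-(benzyloxy)phenyl]-1-hydroxyethyl}phenyl N-isopropylcarbamate F2. Et2NH/DBU cleavage gives 3,5-bis(benzyloxy)-2-{1-[4-(benzyloxy)phenyl]-1-hydroxyethyl}phenol F3, and a trace of acid dehydrates it through 12 to 13. If the carbamoyl group moves to the carbinol oxygen on warming, the same F3 results. This makes only the C8–Cα bond, since the C8a–O bond is already in 1, and it costs one step more.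

Step 7. The likely failures are:
- migration of the acyl group to C6 (para to the phenol oxygen) instead of C4a;
- chelation-assisted loss of the benzyl group next to the new ketone, which would free the C5 oxygen and spoil the regiochemistry of step 8;
- acid-induced ionisation of the C8–Cα bond, with racemisation.

The fallback avoids acid altogether; it sets out from 14 and returns at 16. Amine-catalysed ortho-bromination (NBS, i-Pr2NH cat., CH2Cl2) gives 3,5-bis(benzyloxy)-2-bromo-6-[(1R)-1-(4-benzyloxyphenyl)ethyl]phenol F4. Two equivalents of n-BuLi at −78 °C give the lithium 2-lithiophenoxide F5 by deprotonation and fast bromine–lithium exchange. Acylation with the Weinreb amide 2,N-dimethoxy-N-methylacetamide then gives 16. The step count is unchanged because 15 is bypassed.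

Step 5. The alkene is flanked on ring A by hydroxyl and benzyloxy groups. This may slow binding to rhodium and erode facial selectivity, and the sense of induction must be found by trial. The fallback changes the mechanism; it sets out from 13 and returns at 14. A chiral BINOL-derived phosphoric acid with a Hantzsch ester protonates the alkene to the ion-paired o-quinone methide 12 and delivers hydride to Cα within the chiral ion pair (organocatalytic transfer hydrogenation of 2-(1-arylvinyl)phenols). It makes no compound outside the list (F0).

Step 2. Deprotonation of a benzylic ether CH2, followed by [1,2]-Wittig rearrangement, or metalation at C4, may compete with ortho-lithiation. The fallback avoids deprotonating the ring; it sets out from 1 and returns at 8. Ortho-bromination of 1 (NBS, i-Pr2NH cat.) gives 3,5-bis(benzyloxy)-2-bromophenol F6, and silylation with HN(SiMe3)2 gives [3,5-bis(benzyloxy)-2-bromophenoxy]trimethylsilane F7. Bromine–lithium exchange with n-BuLi at −78 °C gives [3,5-bis(benzyloxy)-2-lithiophenoxy]trimethylsilane F8, whose silyl group shifts from oxygen to carbon (retro-Brook) to give the lithium salt of 7. Tf2O then gives 8. Its own weak point is ortho versus para selectivity in the bromination.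

Further compounds

F1 | step 4 | lithium 1-[2,4-bis(benzyloxy)-6-{[(tert-butyldimethylsilyl)(isopropyl)carbamoyl]oxy}phenyl]-1-[4-(benzyloxy)phenyl]ethoxide | CC(C)N(C(=O)Oc1cc(OCc2ccccc2)cc(OCc2ccccc2)c1C(C)(O[Li])c1ccc(OCc2ccccc2)cc1)[Si](C)(C)C(C)(C)C
F2 | step 4 | 3,5-bis(benzyloxy)-2-{1-[4-(benzyloxy)phenyl]-1-hydroxyethyl}phenyl N-isopropylcarbamate | CC(C)NC(=O)Oc1cc(OCc2ccccc2)cc(OCc2ccccc2)c1C(C)(O)c1ccc(OCc2ccccc2)cc1
F3 | step 4 | 3,5-bis(benzyloxy)-2-{1-[4-(benzyloxy)phenyl]-1-hydroxyethyl}phenol | CC(O)(c1ccc(OCc2ccccc2)cc1)c1c(O)cc(OCc2ccccc2)cc1OCc1ccccc1
F4 | step 7 | 3,5-bis(benzyloxy)-2-bromo-6-[(1R)-1-(4-benzyloxyphenyl)ethyl]phenol | Oc1c(Br)c(OCc2ccccc2)cc(OCc2ccccc2)c1[C@H](C)c1ccc(OCc2ccccc2)cc1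
F5 | step 7 | lithium 3,5-bis(benzyloxy)-6-[(1R)-1-(4-benzyloxyphenyl)ethyl]-2-lithiophenoxide | [Li]Oc1c([Li])c(OCc2ccccc2)cc(OCc2ccccc2)c1[C@H](C)c1ccc(OCc2ccccc2)cc1
F0 | step 5 | none | none
F6 | step 2 | 3,5-bis(benzyloxy)-2-bromophenol | Oc1cc(OCc2ccccc2)cc(OCc2ccccc2)c1Br
F7 | step 2 | [3,5-bis(benzyloxy)-2-bromophenoxy]trimethylsilane | C[Si](C)(C)Oc1cc(OCc2ccccc2)cc(OCc2ccccc2)c1Br
F8 | step 2 | [3,5-bis(benzyloxy)-2-lithiophenoxy]trimethylsilane | C[Si](C)(C)Oc1cc(OCc2ccccc2)cc(OCc2ccccc2)c1[Li]
A1 | alternative 1 | 8-{(1R)-1-[4-(benzyloxy)phenyl]ethyl}-5,7-dihydroxy-3-methoxy-2-(4-methoxyphenyl)-4H-chromen-4-one | COc1ccc(-c2oc3c([C@H](C)c4ccc(OCc5ccccc5)cc4)c(O)cc(O)c3c(=O)c2OC)cc1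
A2 | alternative 1 | methyl (5S)-5-[4-(benzyloxy)phenyl]-4-[5-methoxy-6-(4-methoxyphenyl)-4-oxo-4H-pyran-2-yl]-3-oxohexanoate (epimers at C4) | COC(=O)CC(=O)C([C@H](C)c1ccc(OCc2ccccc2)cc1)c1cc(=O)c(OC)c(-c2ccc(OC)cc2)o1
A3 | alternative 2 | 2-[(1R)-1-(4-benzyloxyphenyl)ethyl]-5-ethoxy-3-(triisopropylsilyloxy)phenol | CCOc1cc(O)c([C@H](C)c2ccc(OCc3ccccc3)cc2)c(O[Si](C(C)C)(C(C)C)C(C)C)c1
A4 | alternative 2 | 3-ethoxycyclobut-2-en-1-one | CCOC1=CC(=O)C1
A5 | alternative 2 | {[(3R)-3-(4-benzyloxyphenyl)but-1-yn-1-yl]oxy}tri(propan-2-yl)silane | C[C@H](c1ccc(OCc2ccccc2)cc1)C#CO[Si](C(C)C)(C(C)C)C(C)C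
A6 | alternative 3 | 1,5-bis(benzyloxy)-2-[(1R)-1-(4-benzyloxyphenyl)ethyl]-3-(methoxymethoxy)benzene | COCOc1cc(OCc2ccccc2)cc(OCc2ccccc2)c1[C@H](C)c1ccc(OCc2ccccc2)cc1
A7 | alternative 3 | 4-(benzyloxy)benzenediazonium tetrafluoroborate | N#[N+]c1ccc(OCc2ccccc2)cc1.F[B-](F)(F)F
A8 | alternative 3 | [2,4-bis(benzyloxy)-6-(methoxymethoxy)phenyl]boronic acid | COCOc1cc(OCc2ccccc2)cc(OCc2ccccc2)c1B(O)O
A9 | alternative 3 | ethene | C=C
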